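**Assumptions:** (E)-1-nitropropene and 4-allyl-2,6-dimethoxyphenol are bought. (S)-Diphenylprolinol TMS ether gives the same (2R,3S)-type syn adduct with these partners as it does with propanal and nitrostyrene. Both phenols are carried as benzyl ethers.

## Retrosynthetic overview
- Target ⇒ bis-O-benzyl 2-aryl-3-methyl-4-benzyl-THF (global hydrogenolysis).
- The THF ring forms last, by acid-mediated dehydrative cyclization of a 1,4-diol through the p-alkoxybenzylic cation. C7 (the aryl-bearing carbon) is set thermodynamically, as the 2,3-trans/2,4-cis isomer.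
- The 1,4-diol comes from ArMgBr addition to a lactol (a masked C7 aldehyde). The lactol comes from Nef reaction of a γ-nitro alcohol.
- The γ-nitro alcohol comes from a Hayashi–Jørgensen Michael addition of 3-arylpropanal to (E)-1-nitropropene. This is the only enantio-determining step and sets C8 and C8' (3,4-trans in the THF).
- The aryl pieces come from 4-allylsyringol and 4-bromoguaiacol.

## Route

**Step 1**
Reactants: 1 (4-allyl-2,6-dimethoxyphenol), 2 (benzyl bromide)
Product: 3 (5-allyl-2-(benzyloxy)-1,3-dimethoxybenzene)
Conditions: BnBr, K2CO3, DMF, rt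
Reagents that add atoms: benzyl bromide, BrCc1ccccc1
Why: Williamson O-benzylation masks the phenol for the Grignard step, and the benzyl group is removed in the last step.

**Step 2**
Reactants: 3
Product: 4 (3-[4-(benzyloxy)-3,5-dimethoxyphenyl]propan-1-ol)
Conditions: 9-BBN, THF, 0 °C → rt; then NaOH, H2O2
Reagents that add atoms: hydrogen peroxide, OO (supplies the OH oxygen)
Why: Hydroboration–oxidation is anti-Markovnikov and regioselective for the terminal allyl alkene, and no stereocenter is formed.

**Step 3**
Reactants: 4
Product: 5 (3-[4-(benzyloxy)-3,5-dimethoxyphenyl]propanal)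
Conditions: Dess–Martin periodinane, NaHCO3, CH2Cl2, rt
Reagents that add atoms: none
Why: Mild oxidation of the primary alcohol to the aldehyde, which is the enamine donor for Step 5.

**Step 4**
Reactants: 6 (4-bromo-2-methoxyphenol), 2 (benzyl bromide)
Product: 7 (1-(benzyloxy)-4-bromo-2-methoxybenzene)
Conditions: BnBr, K2CO3, acetone, reflux
Reagents that add atoms: benzyl bromide, BrCc1ccccc1
Why: O-Benzylation gives the aryl bromide that becomes the Grignard reagent in Step 8.

**Step 5**
Reactants: 5, 8 ((E)-1-nitropropene)
Product: 9 ((2R,3R)-2-{[4-(benzyloxy)-3,5-dimethoxyphenyl]methyl}-3-methyl-4-nitrobutanal)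
Conditions: (S)-diphenylprolinol TMS ether (20 mol %), PhCO2H (20 mol %), toluene, 0 °C → rt, 48 h (5 in excess)
Reagents that add atoms: none (8 is the numbered reactant; the catalyst is not incorporated)
Why: This is an enamine-catalysed Michael addition (Hayashi–Jørgensen). The (E)-enamine attacks the nitroalkene through a synclinal transition state, setting C8' and C8 as the syn adduct (3,4-trans in the THF) with the absolute configuration shown.

**Step 6**
Reactants: 9
Product: 10 ((2R,3R)-2-{[4-(benzyloxy)-3,5-dimethoxyphenyl]methyl}-3-methyl-4-nitrobutan-1-ol)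
Conditions: NaBH4, MeOH, 0 °C, 30 min (can be run in the same pot after diluting Step 5 with MeOH)
Reagents that add atoms: none
Why: Chemoselective aldehyde reduction (nitro and benzyl ethers untouched) removes the epimerizable α-stereocenter, and both stereocenters are retained.

**Step 7**
Reactants: 10
Product: 11 ((3R,4R)-4-{[4-(benzyloxy)-3,5-dimethoxyphenyl]methyl}-3-methyloxolan-2-ol, anomeric mixture)
Conditions: (i) NaOMe, MeOH, 0 °C; (ii) add the nitronate to 2 M aq. H2SO4/THF, 0 °C → rt
Reagents that add atoms: water, O (supplies the carbonyl oxygen)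
Why: The Nef reaction converts the primary nitronate into the aldehyde, which closes at once with the γ-hydroxyl to a lactol. This masks the aldehyde so C8 cannot epimerize, and the anomeric centre is erased later.

**Step 8**
Reactants: 11, 7 (converted in situ to ArMgBr)
Product: 12 ((2R,3R)-4-[4-(benzyloxy)-3-methoxyphenyl]-2-{[4-(benzyloxy)-3,5-dimethoxyphenyl]methyl}-3-methylbutane-1,4-diol, C4 epimeric mixture)
Conditions: 7 + Mg, THF, reflux → ArMgBr (3.5 equiv); then 11, THF, 0 °C → rt; aq. NH4Cl
Reagents that add atoms: 4-(benzyloxy)-3-methoxyphenylmagnesium bromide, COc1cc([Mg]Br)ccc1OCc1ccccc1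
Why: Grignard addition to the hydroxy-aldehyde tautomer of the lactol; the new C7 carbinol is deliberately left uncontrolled because Step 9 resets it.

**Step 9**
Reactants: 12
Product: 13 ((3R,4R,5R)-3-{[4-(benzyloxy)-3,5-dimethoxyphenyl]methyl}-5-[4-(benzyloxy)-3-methoxyphenyl]-4-methyloxolane)
Conditions: p-TsOH·H2O (20 mol %), toluene, 60 °C, 3 h
Reagents that add atoms: none
Why: Acid-catalysed dehydrative 5-exo cyclization via the p-alkoxybenzylic cation, with reversible ionization of C7–O. This funnels C7 to the most stable isomer, with aryl trans to the C8 methyl and cis to the C8' benzyl, while C8 and C8' are untouched.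

**Step 10**
Reactants: 13
Product: 14 (target)
Conditions: H2 (1 atm), 10% Pd/C, EtOAc/MeOH, rt, 2 h
Reagents that add atoms: none (H2 adds only hydrogen)
Why: Hydrogenolysis removes both aryl benzyl ethers, and the THF benzylic C–O bond and all stereocenters survive these neutral, short-exposure conditions.

## Compound list
1 | 4-allyl-2,6-dimethoxyphenol | C=CCc1cc(OC)c(O)c(OC)c1 | starting material
2 | benzyl bromide | BrCc1ccccc1 | starting material
3 | 5-allyl-2-(benzyloxy)-1,3-dimethoxybenzene | C=CCc1cc(OC)c(OCc2ccccc2)c(OC)c1 | intermediate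
4 | 3-[4-(benzyloxy)-3,5-dimethoxyphenyl]propan-1-ol | OCCCc1cc(OC)c(OCc2ccccc2)c(OC)c1 | intermediate
5 | 3-[4-(benzyloxy)-3,5-dimethoxyphenyl]propanal | O=CCCc1cc(OC)c(OCc2ccccc2)c(OC)c1 | intermediate
6 | 4-bromo-2-methoxyphenol | COc1cc(Br)ccc1O | starting material
7 | 1-(benzyloxy)-4-bromo-2-methoxybenzene | COc1cc(Br)ccc1OCc1ccccc1 | intermediate
8 | (E)-1-nitropropene | C/C=C/[N+](=O)[O-] | starting material
9 | (2R,3R)-2-{[4-(benzyloxy)-3,5-dimethoxyphenyl]methyl}-3-methyl-4-nitrobutanal | O=C[C@H](Cc1cc(OC)c(OCc2ccccc2)c(OC)c1)[C@@H](C)C[N+](=O)[O-] | intermediate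
10 | (2R,3R)-2-{[4-(benzyloxy)-3,5-dimethoxyphenyl]methyl}-3-methyl-4-nitrobutan-1-ol | OC[C@H](Cc1cc(OC)c(OCc2ccccc2)c(OC)c1)[C@@H](C)C[N+](=O)[O-] | intermediate
11 | (3R,4R)-4-{[4-(benzyloxy)-3,5-dimethoxyphenyl]methyl}-3-methyloxolan-2-ol (anomeric mixture) | OC1OC[C@H](Cc2cc(OC)c(OCc3ccccc3)c(OC)c2)[C@H]1C | intermediate
12 | (2R,3R)-4-[4-(benzyloxy)-3-methoxyphenyl]-2-{[4-(benzyloxy)-3,5-dimethoxyphenyl]methyl}-3-methylbutane-1,4-diol (C4 epimers) | OC[C@H](Cc1cc(OC)c(OCc2ccccc2)c(OC)c1)[C@@H](C)C(O)c1ccc(OCc2ccccc2)c(OC)c1 | intermediate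
13 | (3R,4R,5R)-bis-O-benzyl THF | COc1cc([C@@H]2OC[C@H](Cc3cc(OC)c(OCc4ccccc4)c(OC)c3)[C@H]2C)ccc1OCc1ccccc1 | intermediate
14 | 4-{[(3R,4R,5R)-5-(4-hydroxy-3-methoxyphenyl)-4-methyloxolan-3-yl]methyl}-2,6-dimethoxyphenol | COc1cc([C@@H]2OC[C@H](Cc3cc(OC)c(O)c(OC)c3)[C@H]2C)ccc1O | target

## Totals
Total step count: 10. Longest linear sequence: 9 steps (Steps 1, 2, 3, 5, 6, 7, 8, 9, 10).

## Three steps most likely to fail
1. **Step 5 (Michael addition to a β-methyl nitroalkene).** It is slow and may give modest dr, ee or yield.
   Fallback: switch to auxiliary control. Convert the acid from 5 to an Evans N-acyl oxazolidinone, add its Ti-enolate to 8, then cleave the auxiliary with LiBH4 to reach nitro alcohol 10. Choose the auxiliary enantiomer that gives the (2R,3R) configuration.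
2. **Step 7 (Nef reaction of a primary nitroalkane).** It may give over-oxidation, oximes or methyl acetal, and an acetal would not react with the Grignard reagent in Step 8.
   Fallback: build lactol 11 by the lactone route. Make the enantioenriched 4-(arylmethyl)butyrolactone by Evans alkylation of N-(3-arylpropanoyl)oxazolidinone with bromoacetate, LiBH4 cleavage and lactonization. Then methylate α to the carbonyl (LiHMDS, MeI, trans to the β-substituent) and reduce with DIBAL at −78 °C.
3. **Step 9 (thermodynamic C7 convergence).** The dr may be only moderate, and E1 elimination to the styrene is possible.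
   Fallback: change to kinetic SN2 closure. Separate the C4 diol epimers of 12 (or recycle the wrong epimer by MnO2 oxidation and reduction), then selectively tosylate the primary alcohol of the correct epimer and close with NaH. This forms the THF with retention at C7, and the configuration is confirmed by NOE.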